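I had no rate constants for this flask and did not look for any, since the earlier runs show a slope that can be frozen.

| flask | left-handed substrate | right-handed substrate | solid reagent | free catalyst | impurity | remark | time |
|---|---|---|---|---|---|---|---|
| teal | 0.40 M | 0.40 M | 0.80 equiv | 0.2 mol% | 0.14 mM | run made earlier |  |
| blue | 0.40 M | 0.40 M | 0.80 equiv | 0.2 mol% | 0.58 mM | run made earlier |  |
| green | 0.40 M | 0.40 M | 0.80 equiv | 0.4 mol% | 0.29 mM | run made earlier |  |
| alpha | 0.40 M | 0.40 M | 0.800 equiv | 0.2 mol% | 0.29 mM |  | 40 min |
| delta | 0.40 M | 0.40 M | 0.800 equiv | 0.2 mol% | 0.29 mM |  | 120 min |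

| run | time / min | right-handed substrate / % | left-handed substrate / % | left-handed product / % |
|---|---|---|---|---|
| teal | 4.00 | 49.9 | 47.1 | 1.9 |
| teal | 6.00 | 50.3 | 47.2 | 4.0 |
| teal | 10.0 | 49.2 | 46.3 | 5.9 |
| teal | 20.0 | 50.3 | 38.5 | 11.0 |
| teal | 30.0 | 49.2 | 32.0 | 18.3 |
| teal | 50.0 | 50.2 | 23.2 | 27.7 |
| blue | 3.00 | 48.7 | 48.9 | 2.8 |
| blue | 10.0 | 49.7 | 47.6 | 2.5 |
| blue | 15.0 | 49.1 | 46.9 | 3.1 |
| blue | 25.0 | 48.7 | 44.1 | 3.3 |
| blue | 40.0 | 50.6 | 41.5 | 9.4 |
| blue | 50.0 | 50.2 | 40.5 | 10.7 |
| green | 4.00 | 49.1 | 45.3 | 5.2 |
| green | 8.00 | 49.0 | 40.8 | 10.8 |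
| green | 15.0 | 49.1 | 32.2 | 16.9 |
| green | 25.0 | 49.0 | 25.6 | 27.0 |
| green | 50.0 | 50.3 | 11.5 | 37.4 |

(scatter of a reading: 1 percentage point)

- free catalyst is single-handed; left-handed substrate and right-handed substrate are mirror images of each other, charged as a racemate, each of them at the stated concentration
- given per volume of solution although it is solid: solid reagent
- at the start none of the solid reagent is in solution
- an excess is the difference of the two amounts in percent of their sum
- an excess is below zero if the other one leads

1. the flask that ends with the higher excess of right-handed substrate over left-handed substrate among what is left of the two, or "neither" when 2 percentage points or less lies between them (alpha / delta / neither)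
2. excess of right-handed substrate over left-handed substrate among what is left of the two at the end, alpha
3. excess of right-handed substrate over left-handed substrate among what is left of the two at the end, delta

Teal and blue look nearly the same, with 0.800 mM of free catalyst in each, and they differ in impurity. Yet at 50.0 min blue holds less left-handed product than teal, 10.7 % against 27.7 %. I took free catalyst charged less impurity as the working amount. That gives 0.660 mM for teal and 0.220 mM for blue, a ratio of 3.00 against 2.59 in product. Teal's product rises along a nearly straight line, so I froze the slope per working amount, the turnover slope, as a fraction of the pair charged: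

teal: 0.140 M⁻¹ s⁻¹
blue: 0.162 M⁻¹ s⁻¹
green, at 25.0 min with 1.31 mM: 0.137 M⁻¹ s⁻¹
mean: 0.146 M⁻¹ s⁻¹

Alpha and delta have a working amount of 0.510 mM. Solid reagent, the limiting reagent, allows a ceiling of 40.0 % of the pair.

product in alpha = slope × working amount × time = 17.9 %
excess = product / (whole pair − product) = 21.8 %
time to the ceiling = 89.2 min

Delta's reading comes later than that, so I put delta at the ceiling, with an excess of 66.7 %.

The forecast chose delta, with 22 % for alpha and 58 % for delta, on the ground that “the impurity appears to kill catalyst one-for-one”. For delta my figure differs from it.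

The flask with the higher excess was delta: alpha gave 22.2 % and delta 61.7 %, below my ceiling figure.

    free catalyst + left-handed substrate ⇌ catalyst intermediate A (K = 9.50 M⁻¹, k = 65.0 M⁻¹ s⁻¹)
    free catalyst + right-handed substrate ⇌ catalyst intermediate B (K = 3.60 M⁻¹, k = 521 M⁻¹ s⁻¹)
    partner + catalyst intermediate A → free catalyst + left-handed product (k = 4.80 M⁻¹ s⁻¹)
    partner + catalyst intermediate B → free catalyst + right-handed product (k = 0.0857 M⁻¹ s⁻¹)
    solid reagent ⇌ partner, rate k5*(cs5 - [partner]) while solid is left; crystals form when [partner] > cs5 (solubility = 47.0 mM, k = 0.0461 s⁻¹)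
    free catalyst + impurity → spent catalyst (k = 2710 M⁻¹ s⁻¹)

My frozen slope gave alpha 17.9 % of left-handed product, and the flask held 18.2 % at 40.0 min. A neighbour, alpha with 0.12 mol% of free catalyst, has a working amount of 0.190 mM, so the slope gives 6.68 % of product and an excess of 7.16 %; that flask stood at 7.35 % and 7.88 %. Delta's excess rests mainly on the return of catalyst intermediate B to free catalyst and right-handed substrate. With that return struck out, delta ends at −2.90 % instead of 61.7 %.

All runs come from a simulation with constants of no real substance, noise included.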